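## Retrosynthetic overview
1. 16 ⇒ 15 (C9–OAc, acetoxylation of a C8 silyl dienol ether) ⇒ 12 (C1–O acyl bond) ⇒ 11 (C1 carbinol by reagent-controlled ketone reduction).
2. 11 ⇒ 10: the C10–CH3 bond comes from methylcuprate 1,4-addition to the unsubstituted enone arm of a spiro[4.5]deca-6,9-diene-1,8-dione. The enolate is kept as its silyl ether.
3. 10 ⇒ 9: the C4–C5 bond comes from an oxidative dearomative semipinacol ring expansion (cyclobutanol → cyclopentanone) of an achiral 1-arylcyclobutanol. This sets C5 and C3 together.
4. 9 ⇒ 2 + 7 (aryllithium + cyclobutanone). 2 comes from m-cresol; 7 comes from 3-oxocyclobutanecarboxylic acid and an isopropenyl metal.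
5. Ring order: ring A (six-membered) enters as the arene and the four-membered ring is bought. Ring B (five-membered) forms last, by expansion of the four-membered ring in the same event that dearomatises ring A.

**Numbering used:** C1 (O-acyl), C2, C3 (isopropenyl), C4, C5 (spiro), C6 (=C–CH3), C7, C8 (C=O), C9 (OAc), C10 (CH–CH3). The target is (1S,3R,5S,9S,10R). On ring B, the isopropenyl group and C6 share one face, and the C1 oxygen and C10 share the other. On ring A, the 10-CH3 lies on the C1 face and the 9-OAc on the C4 face.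

**Iodane Q (reagent, step 4):** 2,2'-{[2-(diacetoxy-λ3-iodanyl)-1,3-phenylene]bis(oxy)}bis(N-mesitylpropanamide), as one enantiomer of the C₂-symmetric form (the SMILES omits its configuration). It is pre-formed from the iodoarene, so no peracid meets the isopropenyl group.
SMILES: CC(Oc1cccc(OC(C)C(=O)Nc2c(C)cc(C)cc2C)c1I(OC(C)=O)OC(C)=O)C(=O)Nc1c(C)cc(C)cc1C

**Choice of Q:** the sense of induction of the new step 4 cannot be predicted with certainty. Q can be made from either lactate enantiomer, and whichever form delivers 10 as drawn is taken.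

## Route

Step 1
Reactants: 1 m-cresol
Product: 2 4-bromo-3-methylphenol
Conditions: NBS (1.0 equiv), MeCN, 0 °C → rt; crystallise
Reagents that add atoms: N-bromosuccinimide, O=C1CCC(=O)N1Br
Why: Electrophilic aromatic bromination goes mainly to the position para to OH and ortho to CH3, the most activated site, and the minor 6-bromide is removed by crystallisation; no stereocentre is formed.

Step 2
Reactants: 3 3-oxocyclobutane-1-carboxylic acid; 4 isopropenylmagnesium bromide
Product: 7 3-(prop-1-en-2-yl)cyclobutan-1-one, via redox-active phthalimidyl ester 5 (not isolated), via isopropenylzinc chloride 6 (not isolated)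
Conditions: 3, N-hydroxyphthalimide, DIC, THF, rt; separately 4 + ZnCl2, THF, 0 °C; combine, Ni(acac)2 (10 mol %), 2,2'-bipyridine (10 mol %), THF/DMF, rt; 1 M HCl work-up
Reagents that add atoms: none
Why: In this nickel-catalysed decarboxylative alkenylation of a redox-active ester, single-electron reduction of 5 releases CO2 and the 3-oxocyclobutyl radical, which nickel couples to the alkenylzinc, a nucleophile too mild to attack the ketone; no stereocentre is formed.

Step 3
Reactants: 2 4-bromo-3-methylphenol; 7 3-(prop-1-en-2-yl)cyclobutan-1-one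
Product: 9 cis-1-(4-hydroxy-2-methylphenyl)-3-(prop-1-en-2-yl)cyclobutan-1-ol, via lithium 4-lithio-3-methylphenoxide 8 (not isolated)
Conditions: 2, t-BuLi (3.1 equiv), THF, −78 °C; then 7, −78 → −20 °C; H2O quench; Et3N-deactivated silica
Reagents that add atoms: none
Why: After deprotonation and bromine–lithium exchange, the aryllithium adds 1,2 to the puckered cyclobutanone anti to the 3-substituent, as is general for 3-substituted cyclobutanones, so OH ends cis to isopropenyl and the minor trans isomer is removed by chromatography.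

Step 4
Reactants: 9 cis-1-(4-hydroxy-2-methylphenyl)-3-(prop-1-en-2-yl)cyclobutan-1-ol
Product: 10 (3R,5S)-6-methyl-3-(prop-1-en-2-yl)spiro[4.5]deca-6,9-diene-1,8-dione
Conditions: iodane Q (1.1 equiv, the enantiomer required for (3R,5S)-10), CH2Cl2/(CF3)2CHOH 10:1, −40 °C
Reagents that add atoms: none
Why: Proposed new method: an enantioselective, desymmetrising oxidative dearomative semipinacol ring expansion in which the phenol exchanges an acetate on the trivalent iodine of Q, the hydrogen-bonded lactamide arms cover one arene face, and O–I heterolysis is concerted with a strain-releasing (about 20 kcal/mol) 1,2-shift of a cyclobutane C–C bond onto the open Re face of the para carbon while the carbinol becomes the C1 ketone; allylic 1,3-strain puts the small OH rather than the non-migrating CH2 beside the ortho methyl, so the face choice also fixes which enantiotopic CH2 migrates and C5 and C3 are set together, with the isopropenyl (cis to OH in 9) ending on the C6 face; the closest known reactions are the racemic PhI(OAc)2-mediated oxidative Wagner–Meerwein/semipinacol shift of 4-(1-hydroxyalkyl)phenols and chiral-iodoarene dearomative spirolactonisation of phenols.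

Step 5
Reactants: 10 (3R,5S)-6-methyl-3-(prop-1-en-2-yl)spiro[4.5]deca-6,9-diene-1,8-dione
Product: 11 (3R,5S,10S)-6,10-dimethyl-3-(prop-1-en-2-yl)-8-[(triethylsilyl)oxy]spiro[4.5]deca-6,8-dien-1-one
Conditions: MeLi (3.0 equiv), CuBr·SMe2 (1.5 equiv), Et2O, −20 °C; then Et3SiCl (3 equiv) and 10, THF, −78 °C; aq NH4Cl/NH3; Et3N-deactivated silica
Reagents that add atoms: methyllithium, [Li]C; chlorotriethylsilane, CC[Si](Cl)(CC)CC
Why: Silyl-chloride-accelerated Gilman conjugate addition picks the only β-unsubstituted enone carbon (C10, not the β-methylated C6) and approaches on the face flanked by the flat C1 carbonyl, which has no hydrogen over the π-system and can bridge Li+, rather than past the C4–H that projects over C10, so the 10-CH3 ends syn to C1 and the enolate is trapped as the cross-conjugated silyl dienol ether that masks C8.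

Step 6
Reactants: 11 (3R,5S,10S)-6,10-dimethyl-3-(prop-1-en-2-yl)-8-[(triethylsilyl)oxy]spiro[4.5]deca-6,8-dien-1-one
Product: 12 (1S,3R,5S,10S)-6,10-dimethyl-3-(prop-1-en-2-yl)-8-[(triethylsilyl)oxy]spiro[4.5]deca-6,8-dien-1-ol
Conditions: (R)-2-methyl-CBS-oxazaborolidine (0.5 equiv), catecholborane (2 equiv), toluene, −78 → −30 °C; aq NaHCO3 work-up
Reagents that add atoms: none
Why: In this Corey–Bakshi–Shibata reduction the only free carbonyl is C1, whose flanks (quaternary C5 as the large group, C2H2 as the small group) suit reagent control, so the (R)-catalyst delivers hydride from the C6 face to give the (1S)-alcohol, and catecholborane at low temperature leaves the alkenes and the silyl dienol ether untouched.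

Step 7
Reactants: 12 (1S,3R,5S,10S)-6,10-dimethyl-3-(prop-1-en-2-yl)-8-[(triethylsilyl)oxy]spiro[4.5]deca-6,8-dien-1-ol; 13 3-methylbut-2-enoyl chloride
Product: 15 (1S,3R,5S,10S)-6,10-dimethyl-3-(prop-1-en-2-yl)-8-[(triethylsilyl)oxy]spiro[4.5]deca-6,8-dien-1-yl 3-methylbut-2-enoate, via lithium alkoxide 14 (not isolated)
Conditions: LiN(SiMe3)2 (1.1 equiv), THF, −78 °C; then 13 (1.5 equiv), −78 → 0 °C
Reagents that add atoms: none
Why: O-acylation of the pre-formed alkoxide forces the hindered alcohol to react without an amine base, which avoids vinylketene formation and deconjugation of the senecioyl unit; it retains C1, and it is safe because the masked C8 carbonyl offers no acceptor for a vinylogous retro-aldol cleavage.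

Step 8
Reactants: 15 (1S,3R,5S,10S)-6,10-dimethyl-3-(prop-1-en-2-yl)-8-[(triethylsilyl)oxy]spiro[4.5]deca-6,8-dien-1-yl 3-methylbut-2-enoate
Product: 16 (1S,3R,5S,9S,10R)-9-acetoxy-6,10-dimethyl-8-oxo-3-(prop-1-en-2-yl)spiro[4.5]dec-6-en-1-yl 3-methylbut-2-enoate
Conditions: Pb(OAc)4 (1.1 equiv), CH2Cl2, −20 → 0 °C
Reagents that add atoms: lead tetraacetate, CC(=O)O[Pb](OC(C)=O)(OC(C)=O)OC(C)=O
Why: In this Rubottom-type lead tetraacetate acetoxylation of a 2-silyloxy-1,3-diene, silicon-to-lead exchange gives a tetravalent lead enolate that passes an acetate to C9 by inner-sphere transfer on the face opposite the neighbouring 10-CH3 (9,10-trans), releasing divalent lead and the C6=C7–C8=O enone, while the far less electron-rich isopropenyl and senecioate alkenes do not react at this temperature.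

## Compound list
1 | m-cresol (3-methylphenol) | Cc1cccc(O)c1 | starting material
2 | 4-bromo-3-methylphenol | Cc1cc(O)ccc1Br | intermediate
3 | 3-oxocyclobutane-1-carboxylic acid | O=C1CC(C(=O)O)C1 | starting material
4 | isopropenylmagnesium bromide | C=C(C)[Mg]Br | starting material
5 | 1,3-dioxoisoindolin-2-yl 3-oxocyclobutane-1-carboxylate | O=C1CC(C(=O)ON2C(=O)c3ccccc3C2=O)C1 | intermediate (not isolated)
6 | isopropenylzinc chloride | C=C(C)[Zn]Cl | intermediate (not isolated)
7 | 3-(prop-1-en-2-yl)cyclobutan-1-one | C=C(C)C1CC(=O)C1 | intermediate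
8 | lithium 4-lithio-3-methylphenoxide | [Li]Oc1ccc([Li])c(C)c1 | intermediate (not isolated)
9 | cis-1-(4-hydroxy-2-methylphenyl)-3-(prop-1-en-2-yl)cyclobutan-1-ol (OH and isopropenyl on the same face, aryl opposite; achiral) | C=C(C)[C@H]1C[C@](O)(c2ccc(O)cc2C)C1 | intermediate
10 | (3R,5S)-6-methyl-3-(prop-1-en-2-yl)spiro[4.5]deca-6,9-diene-1,8-dione | C=C(C)[C@H]1CC(=O)[C@]2(C1)C(C)=CC(=O)C=C2 | intermediate
11 | (3R,5S,10S)-6,10-dimethyl-3-(prop-1-en-2-yl)-8-[(triethylsilyl)oxy]spiro[4.5]deca-6,8-dien-1-one | C=C(C)[C@H]1CC(=O)[C@]2(C1)C(C)=CC(O[Si](CC)(CC)CC)=C[C@@H]2C | intermediate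
12 | (1S,3R,5S,10S)-6,10-dimethyl-3-(prop-1-en-2-yl)-8-[(triethylsilyl)oxy]spiro[4.5]deca-6,8-dien-1-ol | C=C(C)[C@H]1C[C@H](O)[C@]2(C1)C(C)=CC(O[Si](CC)(CC)CC)=C[C@@H]2C | intermediate
13 | 3-methylbut-2-enoyl chloride (senecioyl chloride) | CC(C)=CC(=O)Cl | starting material
14 | lithium alkoxide of 12 | C=C(C)[C@H]1C[C@H](O[Li])[C@]2(C1)C(C)=CC(O[Si](CC)(CC)CC)=C[C@@H]2C | intermediate (not isolated)
15 | (1S,3R,5S,10S)-6,10-dimethyl-3-(prop-1-en-2-yl)-8-[(triethylsilyl)oxy]spiro[4.5]deca-6,8-dien-1-yl 3-methylbut-2-enoate | C=C(C)[C@H]1C[C@H](OC(=O)C=C(C)C)[C@]2(C1)C(C)=CC(O[Si](CC)(CC)CC)=C[C@@H]2C | intermediate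
16 | (1S,3R,5S,9S,10R)-9-acetoxy-6,10-dimethyl-8-oxo-3-(prop-1-en-2-yl)spiro[4.5]dec-6-en-1-yl 3-methylbut-2-enoate (CNP0218315.1) | C=C(C)[C@H]1C[C@H](OC(=O)C=C(C)C)[C@]2(C1)C(C)=CC(=O)[C@@H](OC(C)=O)[C@@H]2C | target

## Step count
- **Total steps:** 8.
- **Longest linear sequence:** 7 (steps 1, 3, 4, 5, 6, 7, 8 from m-cresol; the same length from acid 3 through step 2).

## Three steps most likely to fail

**(a) Step 4, the proposed new ring expansion.**
- The iodine sits on the phenol oxygen, para to the reacting carbon, so face discrimination is remote.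
- Any leakage to a free phenoxenium ion in the fluorinated alcohol gives racemic product.
- The diastereoselectivity rests only on OH being smaller than the ring CH2 next to the ortho methyl.

The fallback uses known chemistry and sets out from 9. PhI(OAc)2 in (CF3)2CHOH at 0 °C, the established achiral hypervalent-iodine oxidative semipinacol shift, gives the racemate. This is 10 together with its mirror image (3S,5R)-6-methyl-3-(prop-1-en-2-yl)spiro[4.5]deca-6,9-diene-1,8-dione F1. Preparative SFC on an amylose-carbamate chiral phase separates the two, and the route is rejoined at 10.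

**(b) Step 5, the cuprate addition.**
- The preference for the C1-carbonyl face over the C4H2 face is only a steric and chelation argument.
- Electron transfer to the 4-acyl dienone could trigger deacylative rearomatisation.

The fallback sets out from 10 and replaces steric control by a directing group.
1. (R)-2-Methyl-CBS-oxazaborolidine and catecholborane, with a pH 7 work-up, first reduce the more electrophilic C1 ketone. This gives (1S,3R,5S)-1-hydroxy-6-methyl-3-(prop-1-en-2-yl)spiro[4.5]deca-6,9-dien-8-one F2.
2. AlMe3 (3 equiv, CH2Cl2, −78 → 0 °C) forms the covalent aluminium alkoxide. It delivers methyl through a six-membered transition state to C10 on the C1 face, the known hydroxyl-directed organoaluminium conjugate addition of quinol-type dienones. The product is (1S,3R,5S,10S)-1-hydroxy-6,10-dimethyl-3-(prop-1-en-2-yl)spiro[4.5]dec-6-en-8-one F3.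
3. Neutral acylation with 13, pyridine and DMAP gives (1S,3R,5S,10S)-6,10-dimethyl-8-oxo-3-(prop-1-en-2-yl)spiro[4.5]dec-6-en-1-yl 3-methylbut-2-enoate F4.
4. Kinetic deprotonation at C9 with LiN(SiMe3)2 in the presence of Et3SiCl (THF, −78 °C) brings the material back to the route at 15.

**(c) Step 6, the C1 reduction.**
- Both carbonyl faces are flanked by a methyl group (6-CH3 on one, 10-CH3 on the other), so the reaction may be slow.
- The isopropenyl group lies on the face that hydride must use, so the substrate bias may oppose the catalyst.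

The fallback sets out from 11 and exploits that bias. LiBH(s-Bu)3 (THF, −78 °C) attacks from the C10 face and gives (1R,3R,5S,10S)-6,10-dimethyl-3-(prop-1-en-2-yl)-8-[(triethylsilyl)oxy]spiro[4.5]deca-6,8-dien-1-ol F5. A Mitsunobu esterification with 3-methylbut-2-enoic acid, PPh3 and DIAD (toluene, 0 °C → rt) then inverts C1 and installs the ester in one operation. The route is rejoined at 15.

## Further compounds
F1 | step 4 | (3S,5R)-6-methyl-3-(prop-1-en-2-yl)spiro[4.5]deca-6,9-diene-1,8-dione | C=C(C)[C@@H]1CC(=O)[C@@]2(C1)C(C)=CC(=O)C=C2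
F2 | step 5 | (1S,3R,5S)-1-hydroxy-6-methyl-3-(prop-1-en-2-yl)spiro[4.5]deca-6,9-dien-8-one | C=C(C)[C@H]1C[C@H](O)[C@]2(C1)C(C)=CC(=O)C=C2
F3 | step 5 | (1S,3R,5S,10S)-1-hydroxy-6,10-dimethyl-3-(prop-1-en-2-yl)spiro[4.5]dec-6-en-8-one | C=C(C)[C@H]1C[C@H](O)[C@]2(C1)C(C)=CC(=O)C[C@@H]2C
F4 | step 5 | (1S,3R,5S,10S)-6,10-dimethyl-8-oxo-3-(prop-1-en-2-yl)spiro[4.5]dec-6-en-1-yl 3-methylbut-2-enoate | C=C(C)[C@H]1C[C@H](OC(=O)C=C(C)C)[C@]2(C1)C(C)=CC(=O)C[C@@H]2C
F5 | step 6 | (1R,3R,5S,10S)-6,10-dimethyl-3-(prop-1-en-2-yl)-8-[(triethylsilyl)oxy]spiro[4.5]deca-6,8-dien-1-ol | C=C(C)[C@H]1C[C@@H](O)[C@]2(C1)C(C)=CC(O[Si](CC)(CC)CC)=C[C@@H]2C
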